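A ratio tells me whether to hold the next flask to its longest time: late target over the first nucleophile taken up.

common to all: first nucleophile 0.396 M; second nucleophile 0.528 M

| charge | starting material | remark | time |
|---|---|---|---|
| east | 0.62 M | run made earlier |  |
| north-east | 0.97 M | run made earlier |  |
| flask | 0.44 M |  | 15 d |

| run | time / d | target / % |
|---|---|---|
| east | 0.167 | 22.4 |
| east | 0.417 | 34.6 |
| east | 0.833 | 22.1 |
| east | 1.67 | 8.6 |
| east | 4.00 | 4.9 |
| east | 8.00 | 5.5 |
| east | 20.0 | 5.5 |
| north-east | 0.167 | 25.1 |
| north-east | 0.417 | 23.6 |
| north-east | 0.833 | 12.5 |
| north-east | 1.67 | 4.3 |
| north-east | 4.00 | 3.7 |
| north-east | 8.00 | 3.6 |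
| north-east | 20.0 | 3.2 |

(standard deviation of a reading: 0.5 percentage points)

1. time up to 15 d at which target stands highest
2. the amount of target, in percent of the starting material charged, at that time

- steps thought possible: starting material -> intermediate; first nucleophile + intermediate -> target; second nucleophile + intermediate -> other capture product; intermediate -> solvolysis product; target <-> isomer of the product; 2 second nucleophile -> self-condensation product

In the east run target lies flat at 5.5 % and 5.5 %. I take the first nucleophile there as the limiting reagent, its charge being smaller than that of the starting material. Counting its whole charge as taken up, the last reading gives the late share, c(target) late over c(first nucleophile) taken up, as 8.61 %. The north-east run, with 1.56 times the starting material and the same first nucleophile, gives 7.84 % at its last reading.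

For the new flask, even full uptake of the first nucleophile gives 7.75 % of the starting material charged as late target, well below the east reading of 34.6 % at 0.417 d. So I keep the charges and do not plan to hold to 15 d. The ratio carries no time, so I take the stopping time from that east reading, near 0.417 d, and expect about the same height.

The forecast differs from my figure: it gives 42 % at 0.6 d, in its words “The peak should therefore come later and stand higher”.

The flask peaks at 0.431 d with 34.2 %. Changing only the starting material from the east run to this charge moves the highest target from 34.7 % to 34.2 %. At 15.0 d the flask has 23 % of its first nucleophile left, so the late share gives 5.95 %, and the flask holds 5.76 %.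

    starting material → intermediate (k = 0.160 h⁻¹)
    first nucleophile + intermediate → target (k = 98.0 L mol⁻¹ h⁻¹)
    second nucleophile + intermediate → other capture product (k = 900 L mol⁻¹ h⁻¹)
    intermediate → solvolysis product (k = 2.00 h⁻¹)
    target ⇌ isomer of the product (K = 11.0, k = 0.0840 h⁻¹)
    2 second nucleophile → self-condensation product (k = 4.00 L mol⁻¹ h⁻¹)

In a neighbour flask charged with 0.099 M of first nucleophile, full uptake and the late share give 1.94 % of target at the end. The computed neighbour has 0 % of that nucleophile left and holds 1.87 % of target.

The earlier runs and the new flask come from a simulation for an exercise.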